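Germacranolide numbering: C1 ketone, C2=C3, C4(=C15), C5–O–C10 ether bridge, C6 lactone oxygen, C8 angelate, C9H2. The oxepane (O, C5–C10) is disconnected at C9–C10: O–C10(Me)(C=O)–C9H2 is the retron of an oxonium-ylide [2,3]-shift. A 3-methyleneoxane (O, C5–C8, one OCH2) carries an α-diazopropanoate on the C6 oxygen; copper-carbenoid capture by the ring oxygen and the shift insert C10 between O and the methylene terminus. One operation expands oxane to oxepane, sets quaternary C10 through the tether (C1 and the C6 oxygen are cis) and leaves a C8 methylene for the angelate oxygen. A final ene–yne metathesis closes the dienone ring.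

Key step: step 10

Remark: the remaining germacrane locants are C7 (lactone-bearing CH), C11(=C13H2), C12 (lactone C=O) and C14 (methyl on C10); compounds 1, 2, 6, 9, 15 and 22 are taken as commercial.

Step 1
Reactants: 1 3-(triisopropylsilyl)prop-2-ynal; 2 allyl methoxymethyl ether
Product: 5 (3S,4S)-4-(methoxymethoxy)-1-(triisopropylsilyl)hex-5-en-1-yn-3-ol, via allyllithium 3 (not isolated), via allylborane 4 (not isolated)
Conditions: 2, s-BuLi, THF, −78 °C; (+)-Ipc2BOMe; BF3·OEt2; then 1, −78 °C; NaOH, H2O2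
Reagents that add atoms: none
Why: Brown γ-alkoxyallylboration, in which the (Z)-γ-alkoxyallylborane adds through a closed chair transition state so that the Z geometry gives the syn diol monoether and the isopinocampheyl groups from (−)-α-pinene select the aldehyde face that should give C3 and C4 of 5 (the future C5 and C6) as S,S.

Step 2
Reactants: 5 (3S,4S)-4-(methoxymethoxy)-1-(triisopropylsilyl)hex-5-en-1-yn-3-ol; 6 3-chloro-2-(chloromethyl)prop-1-ene
Product: 7 (3S,4S)-3-{[2-(chloromethyl)prop-2-en-1-yl]oxy}-4-(methoxymethoxy)-1-(triisopropylsilyl)hex-5-en-1-yne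
Conditions: NaH, Bu4NI (cat.), THF/DMF, 0 °C to rt, 6 in excess
Reagents that add atoms: none
Why: Williamson etherification of the only free hydroxyl with an allylic chloride, the excess of the bis-electrophile suppressing double alkylation and no stereocentre being touched.

Step 3
Reactants: 7 (3S,4S)-3-{[2-(chloromethyl)prop-2-en-1-yl]oxy}-4-(methoxymethoxy)-1-(triisopropylsilyl)hex-5-en-1-yne
Product: 8 (2S,3S)-5-(chloromethyl)-3-(methoxymethoxy)-2-[(triisopropylsilyl)ethynyl]-3,6-dihydro-2H-pyran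
Conditions: second-generation Grubbs catalyst (5 mol %), CH2Cl2, 40 °C
Reagents that add atoms: none
Why: Ring-closing metathesis of a monosubstituted with a 1,1-disubstituted alkene should close the six-membered ring, the bulky silylalkyne staying out of the metathesis.

Step 4
Reactants: 8 (2S,3S)-5-(chloromethyl)-3-(methoxymethoxy)-2-[(triisopropylsilyl)ethynyl]-3,6-dihydro-2H-pyran; 9 mono-tert-butyl malonate
Product: 10 tert-butyl {(5S,6S)-5-(methoxymethoxy)-6-[(triisopropylsilyl)ethynyl]-5,6-dihydro-2H-pyran-3-yl}methyl malonate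
Conditions: Cs2CO3, NaI (cat.), DMF, rt
Reagents that add atoms: none
Why: SN2 O-alkylation of the caesium carboxylate at the primary allylic chloride gives the allylic malonate directly.

Step 5
Reactants: 10 tert-butyl {(5S,6S)-5-(methoxymethoxy)-6-[(triisopropylsilyl)ethynyl]-5,6-dihydro-2H-pyran-3-yl}methyl malonate
Product: 12 3-(tert-butoxy)-2-{(2S,3S,4R)-3-(methoxymethoxy)-5-methylidene-2-[(triisopropylsilyl)ethynyl]oxan-4-yl}-3-oxopropanoic acid, via silyl ketene acetal 11 (not isolated)
Conditions: LiN(SiMe3)2, Me3SiCl, THF, −78 °C to reflux; aq. citric acid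
Reagents that add atoms: none
Why: Ireland–Claisen rearrangement, in which the malonate silyl ketene acetal delivers its carbon through a chair [3,3] transition state to the ring terminus on the face anti to the neighbouring OMOM and alkynyl groups, which sets C7 trans to the C6 oxygen and turns the ring alkene into the exocyclic methylene (the malonate carbon is a stereocentre of no consequence).

Step 6
Reactants: 12 3-(tert-butoxy)-2-{(2S,3S,4R)-3-(methoxymethoxy)-5-methylidene-2-[(triisopropylsilyl)ethynyl]oxan-4-yl}-3-oxopropanoic acid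
Product: 13 tert-butyl 2-{(2S,3S,4S)-3-(methoxymethoxy)-5-methylidene-2-[(triisopropylsilyl)ethynyl]oxan-4-yl}prop-2-enoate
Conditions: paraformaldehyde, Et2NH, THF, reflux
Reagents that add atoms: formaldehyde (as paraformaldehyde), C=O
Why: Mannich condensation of the malonic half-acid followed by decarboxylative elimination (decarboxylative methylenation) should give the 2-substituted acrylate and removes the stray stereocentre.

Step 7
Reactants: 13 tert-butyl 2-{(2S,3S,4S)-3-(methoxymethoxy)-5-methylidene-2-[(triisopropylsilyl)ethynyl]oxan-4-yl}prop-2-enoate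
Product: 14 tert-butyl 2-{(2S,3S,4S)-3-hydroxy-5-methylidene-2-[(triisopropylsilyl)ethynyl]oxan-4-yl}prop-2-enoate
Conditions: B-bromocatecholborane, CH2Cl2, −78 °C; aq. NaHCO3
Reagents that add atoms: none
Why: Lewis-acid acetal cleavage, B-bromocatecholborane removing methoxymethyl ethers much faster than it attacks tert-butyl esters or allylic ethers, with a neutral work-up that should leave the trans hydroxy ester unlactonised.

Step 8
Reactants: 14 tert-butyl 2-{(2S,3S,4S)-3-hydroxy-5-methylidene-2-[(triisopropylsilyl)ethynyl]oxan-4-yl}prop-2-enoate; 15 ethyl 2-methyl-3-oxobutanoate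
Product: 16 (2S,3S,4S)-4-[3-(tert-butoxy)-3-oxoprop-1-en-2-yl]-5-methylidene-2-[(triisopropylsilyl)ethynyl]oxan-3-yl 2-methyl-3-oxobutanoate
Conditions: DMAP (0.3 equiv), toluene, 110 °C, 4 Å molecular sieves
Reagents that add atoms: none
Why: DMAP-promoted transesterification of a β-keto ester through its acylketene, which is reactive enough to be captured by the hindered secondary alcohol and is driven by loss of ethanol.

Step 9
Reactants: 16 (2S,3S,4S)-4-[3-(tert-butoxy)-3-oxoprop-1-en-2-yl]-5-methylidene-2-[(triisopropylsilyl)ethynyl]oxan-3-yl 2-methyl-3-oxobutanoate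
Product: 17 (2S,3S,4S)-4-[3-(tert-butoxy)-3-oxoprop-1-en-2-yl]-5-methylidene-2-[(triisopropylsilyl)ethynyl]oxan-3-yl 2-diazopropanoate
Conditions: 4-acetamidobenzenesulfonyl azide, DBU, MeCN, 0 °C to rt
Reagents that add atoms: 4-acetamidobenzenesulfonyl azide, CC(=O)Nc1ccc(cc1)S(=O)(=O)N=[N+]=[N-]
Why: Deacylative Regitz diazo transfer, in which the enolate of the α-substituted β-keto ester attacks the sulfonyl azide and the acetyl group leaves on the sulfonamide nitrogen to give the α-diazopropanoate.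

Step 10
Reactants: 17 (2S,3S,4S)-4-[3-(tert-butoxy)-3-oxoprop-1-en-2-yl]-5-methylidene-2-[(triisopropylsilyl)ethynyl]oxan-3-yl 2-diazopropanoate
Product: 19 tert-butyl 2-{(1S,4S,5S,9S)-1-methyl-3-methylidene-7-oxo-9-[(triisopropylsilyl)ethynyl]-6,8-dioxabicyclo[3.2.2]nonan-4-yl}prop-2-enoate, via oxonium ylide 18 (not isolated)
Conditions: Cu(hfacac)2 (5 mol %), CH2Cl2, 40 °C, slow addition of 17
Reagents that add atoms: none
Why: Loss of N2 gives a copper carbenoid that is captured by the axial lone pair of the oxane oxygen (reachable in the chair that places the C6 ester oxygen axial), and the oxonium ylide 18 then forms the C9–C10 bond at the exocyclic methylene terminus while the ring O–CH2 bond breaks, a [2,3]-sigmatropic shift through a five-membered envelope (a [1,2]-shift of the same allylic carbon would give the identical product because the 2-methylenepropane-1,3-diyl unit is symmetric). The closest known reaction type is the catalytic oxonium ylide formation/[2,3]-rearrangement of diazo carbonyl compounds tethered to cyclic allylic ethers, which is used to make ring-expanded and bridged ethers; the endocyclic O–CH2/exocyclic methylene arrangement used here is its less common one-carbon variant. Two rings are closed: the six-membered 1,4-dioxan-2-one by attack of oxygen on the carbenoid carbon (a bridged bicyclo[3.3.1] ylide), and the seven-membered oxepane by the sigmatropic one-carbon ring expansion of the oxane. The only new stereocentre, quaternary C10, is fixed by the tether: its carbonyl stays bonded to the C6 oxygen and so lies on the face of that oxygen, which puts the methyl group on the opposite face (10S). The step needs ylide formation to beat cyclopropanation of the nearby methylene, C–H insertion at C7 and 1,2-hydride shift of the methyl carbenoid; the electrophilic copper hexafluoroacetylacetonate carbenoid favours lone-pair capture, the acrylate is electron-poor and the silylalkyne is shielded.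

Step 11
Reactants: 19 tert-butyl 2-{(1S,4S,5S,9S)-1-methyl-3-methylidene-7-oxo-9-[(triisopropylsilyl)ethynyl]-6,8-dioxabicyclo[3.2.2]nonan-4-yl}prop-2-enoate
Product: 20 tert-butyl 2-{(1S,4S,5S,9S)-1-methyl-3,7-dioxo-9-[(triisopropylsilyl)ethynyl]-6,8-dioxabicyclo[3.2.2]nonan-4-yl}prop-2-enoate
Conditions: O3, CH2Cl2, −78 °C, Sudan Red 7B end-point; PPh3
Reagents that add atoms: ozone, [O-][O+]=O
Why: Ozonolysis, the isolated 1,1-disubstituted alkene being far more electron-rich than the acrylate and the silylalkyne reacting much more slowly, so that only the C8 methylene should be cleaved to the ketone.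

Step 12
Reactants: 20 tert-butyl 2-{(1S,4S,5S,9S)-1-methyl-3,7-dioxo-9-[(triisopropylsilyl)ethynyl]-6,8-dioxabicyclo[3.2.2]nonan-4-yl}prop-2-enoate
Product: 21 tert-butyl 2-{(1S,3R,4R,5S,9S)-3-hydroxy-1-methyl-7-oxo-9-[(triisopropylsilyl)ethynyl]-6,8-dioxabicyclo[3.2.2]nonan-4-yl}prop-2-enoate
Conditions: LiAlH(OtBu)3, THF, −78 to −20 °C
Reagents that add atoms: none
Why: Diastereoselective ketone reduction by a bulky hydride that tolerates esters, which should attack from the face of the three-carbon bridge that looks at the flat lactone bridge and is anti to the C7 acrylate side chain, so that the C8 alcohol is cis to that side chain while the tert-butyl ester is too hindered to lactonise with it.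

Step 13
Reactants: 21 tert-butyl 2-{(1S,3R,4R,5S,9S)-3-hydroxy-1-methyl-7-oxo-9-[(triisopropylsilyl)ethynyl]-6,8-dioxabicyclo[3.2.2]nonan-4-yl}prop-2-enoate; 22 angelic acid
Product: 24 (1S,3R,4R,5S,9S)-4-[3-(tert-butoxy)-3-oxoprop-1-en-2-yl]-1-methyl-7-oxo-9-[(triisopropylsilyl)ethynyl]-6,8-dioxabicyclo[3.2.2]nonan-3-yl (2Z)-2-methylbut-2-enoate, via mixed anhydride 23 (not isolated)
Conditions: 22, 2,4,6-trichlorobenzoyl chloride, Et3N, toluene, rt; then 21, 75 °C
Reagents that add atoms: none
Why: Yamaguchi-type mixed-anhydride esterification run without a nucleophilic catalyst, which should acylate the hindered alcohol with retention at C8 and without isomerising the Z double bond of the angelate.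

Step 14
Reactants: 24 (1S,3R,4R,5S,9S)-4-[3-(tert-butoxy)-3-oxoprop-1-en-2-yl]-1-methyl-7-oxo-9-[(triisopropylsilyl)ethynyl]-6,8-dioxabicyclo[3.2.2]nonan-3-yl (2Z)-2-methylbut-2-enoate
Product: 25 (1S,3R,4R,5S,9S)-4-[3-(tert-butoxy)-3-oxoprop-1-en-2-yl]-9-ethynyl-1-methyl-7-oxo-6,8-dioxabicyclo[3.2.2]nonan-3-yl (2Z)-2-methylbut-2-enoate
Conditions: Bu4NF, AcOH, THF, 0 °C
Reagents that add atoms: none
Why: Fluoride-induced cleavage of the alkynyl C–Si bond, buffered with acetic acid so that the lactone and the esters should survive.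

Step 15
Reactants: 25 (1S,3R,4R,5S,9S)-4-[3-(tert-butoxy)-3-oxoprop-1-en-2-yl]-9-ethynyl-1-methyl-7-oxo-6,8-dioxabicyclo[3.2.2]nonan-3-yl (2Z)-2-methylbut-2-enoate
Product: 26 (2S,4R,5S,6S,7S)-2-acryloyl-5-[3-(tert-butoxy)-3-oxoprop-1-en-2-yl]-7-ethynyl-6-hydroxy-2-methyloxepan-4-yl (2Z)-2-methylbut-2-enoate
Conditions: vinylmagnesium bromide (1.3 equiv), THF, −78 °C; AcOH quench at −78 °C
Reagents that add atoms: vinylmagnesium bromide, C=C[Mg]Br
Why: Acyl substitution at the strained α-alkoxy lactone, whose tetrahedral magnesium alkoxide is held by chelation to the neighbouring ether oxygen until the cold quench and so should add only once, while the hindered conjugated angelate and tert-butyl acrylate react more slowly.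

Step 16
Reactants: 26 (2S,4R,5S,6S,7S)-2-acryloyl-5-[3-(tert-butoxy)-3-oxoprop-1-en-2-yl]-7-ethynyl-6-hydroxy-2-methyloxepan-4-yl (2Z)-2-methylbut-2-enoate
Product: 28 (5S,6S,7R,8R,10S)-configured oxepane-fused α-methylene-γ-butyrolactone (C6–O and C7) with the C8 angelate and with methyl and acryloyl on C10 and ethynyl on C5, via hydroxy acid 27 (not isolated)
Conditions: CF3CO2H, CH2Cl2, 0 °C to rt
Reagents that add atoms: none
Why: Acidolysis of the tert-butyl ester followed by acid-catalysed lactonisation of the γ-hydroxy acid onto the C6 hydroxyl should give the trans-fused α-methylene lactone without touching a stereocentre, before the dienone that a free C6 hydroxyl could attack exists.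

Step 17
Reactants: 28 (5S,6S,7R,8R,10S)-configured oxepane-fused α-methylene-γ-butyrolactone with the C8 angelate and with methyl and acryloyl on C10 and ethynyl on C5
Product: 30 (5S,6S,7R,8R,10S)-8-angeloyloxy-5,10-epoxy-1-oxogermacra-2,4(15),11(13)-trien-12,6-olide (CNP0282559.1), via diene 29 (not isolated)
Conditions: second-generation Hoveyda–Grubbs catalyst (10 mol %), ethene (1 atm), toluene, 60 °C; then argon purge, 80 °C
Reagents that add atoms: ethene, C=C
Why: Tandem enyne cross-metathesis of the terminal alkyne with ethene (giving the 2-substituted butadiene) and ring-closing metathesis of its vinyl group with the vinyl ketone, which should close the seven-membered dienone ring with the cis C2=C3 bond that the ring enforces, the two arms being cis on the oxepane.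

Compound list
1 | 3-(triisopropylsilyl)prop-2-ynal | O=CC#C[Si](C(C)C)(C(C)C)C(C)C | starting material
2 | allyl methoxymethyl ether | C=CCOCOC | starting material
3 | (Z)-3-(methoxymethoxy)allyllithium | [Li]C/C=C\OCOC | intermediate
4 | (Z)-[3-(methoxymethoxy)allyl]diisopinocampheylborane (isopinocampheyl groups from (−)-α-pinene) | COCO/C=C\CB([C@H]1C[C@H]2C[C@@H]([C@@H]1C)C2(C)C)[C@H]1C[C@H]2C[C@@H]([C@@H]1C)C2(C)C | intermediate
5 | (3S,4S)-4-(methoxymethoxy)-1-(triisopropylsilyl)hex-5-en-1-yn-3-ol | C=C[C@H](OCOC)[C@@H](O)C#C[Si](C(C)C)(C(C)C)C(C)C | intermediate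
6 | 3-chloro-2-(chloromethyl)prop-1-ene | C=C(CCl)CCl | starting material
7 | (3S,4S)-3-{[2-(chloromethyl)prop-2-en-1-yl]oxy}-4-(methoxymethoxy)-1-(triisopropylsilyl)hex-5-en-1-yne | C=C[C@H](OCOC)[C@@H](OCC(=C)CCl)C#C[Si](C(C)C)(C(C)C)C(C)C | intermediate
8 | (2S,3S)-5-(chloromethyl)-3-(methoxymethoxy)-2-[(triisopropylsilyl)ethynyl]-3,6-dihydro-2H-pyran | ClCC1=C[C@H](OCOC)[C@H](C#C[Si](C(C)C)(C(C)C)C(C)C)OC1 | intermediate
9 | mono-tert-butyl malonate | OC(=O)CC(=O)OC(C)(C)C | starting material
10 | tert-butyl {(5S,6S)-5-(methoxymethoxy)-6-[(triisopropylsilyl)ethynyl]-5,6-dihydro-2H-pyran-3-yl}methyl malonate | CC(C)(C)OC(=O)CC(=O)OCC1=C[C@H](OCOC)[C@H](C#C[Si](C(C)C)(C(C)C)C(C)C)OC1 | intermediate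
11 | O-trimethylsilyl ketene acetal of 10 (allyl ester side) | CC(C)(C)OC(=O)C=C(O[Si](C)(C)C)OCC1=C[C@H](OCOC)[C@H](C#C[Si](C(C)C)(C(C)C)C(C)C)OC1 | intermediate
12 | 3-(tert-butoxy)-2-{(2S,3S,4R)-3-(methoxymethoxy)-5-methylidene-2-[(triisopropylsilyl)ethynyl]oxan-4-yl}-3-oxopropanoic acid (epimers at the malonate carbon) | C=C1CO[C@@H](C#C[Si](C(C)C)(C(C)C)C(C)C)[C@@H](OCOC)[C@@H]1C(C(=O)O)C(=O)OC(C)(C)C | intermediate
13 | tert-butyl 2-{(2S,3S,4S)-3-(methoxymethoxy)-5-methylidene-2-[(triisopropylsilyl)ethynyl]oxan-4-yl}prop-2-enoate | C=C1CO[C@@H](C#C[Si](C(C)C)(C(C)C)C(C)C)[C@@H](OCOC)[C@@H]1C(=C)C(=O)OC(C)(C)C | intermediate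
14 | tert-butyl 2-{(2S,3S,4S)-3-hydroxy-5-methylidene-2-[(triisopropylsilyl)ethynyl]oxan-4-yl}prop-2-enoate | C=C1CO[C@@H](C#C[Si](C(C)C)(C(C)C)C(C)C)[C@@H](O)[C@@H]1C(=C)C(=O)OC(C)(C)C | intermediate
15 | ethyl 2-methyl-3-oxobutanoate | CCOC(=O)C(C)C(C)=O | starting material
16 | (2S,3S,4S)-4-[3-(tert-butoxy)-3-oxoprop-1-en-2-yl]-5-methylidene-2-[(triisopropylsilyl)ethynyl]oxan-3-yl 2-methyl-3-oxobutanoate | C=C1CO[C@@H](C#C[Si](C(C)C)(C(C)C)C(C)C)[C@@H](OC(=O)C(C)C(C)=O)[C@@H]1C(=C)C(=O)OC(C)(C)C | intermediate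
17 | (2S,3S,4S)-4-[3-(tert-butoxy)-3-oxoprop-1-en-2-yl]-5-methylidene-2-[(triisopropylsilyl)ethynyl]oxan-3-yl 2-diazopropanoate | C=C1CO[C@@H](C#C[Si](C(C)C)(C(C)C)C(C)C)[C@@H](OC(=O)C(C)=[N+]=[N-])[C@@H]1C(=C)C(=O)OC(C)(C)C | intermediate
18 | bridged oxonium ylide (ring oxygen bonded to the ester α-carbanion; 1,4-dioxan-2-one ring fused across O and C6 of the oxane) | C=C1C[O+]2[C-](C)C(=O)O[C@H]([C@@H]2C#C[Si](C(C)C)(C(C)C)C(C)C)[C@@H]1C(=C)C(=O)OC(C)(C)C | intermediate
19 | tert-butyl 2-{(1S,4S,5S,9S)-1-methyl-3-methylidene-7-oxo-9-[(triisopropylsilyl)ethynyl]-6,8-dioxabicyclo[3.2.2]nonan-4-yl}prop-2-enoate | C=C1C[C@]2(C)O[C@@H](C#C[Si](C(C)C)(C(C)C)C(C)C)[C@@H](OC2=O)[C@@H]1C(=C)C(=O)OC(C)(C)C | intermediate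
20 | tert-butyl 2-{(1S,4S,5S,9S)-1-methyl-3,7-dioxo-9-[(triisopropylsilyl)ethynyl]-6,8-dioxabicyclo[3.2.2]nonan-4-yl}prop-2-enoate | O=C1C[C@]2(C)O[C@@H](C#C[Si](C(C)C)(C(C)C)C(C)C)[C@@H](OC2=O)[C@@H]1C(=C)C(=O)OC(C)(C)C | intermediate
21 | tert-butyl 2-{(1S,3R,4R,5S,9S)-3-hydroxy-1-methyl-7-oxo-9-[(triisopropylsilyl)ethynyl]-6,8-dioxabicyclo[3.2.2]nonan-4-yl}prop-2-enoate | O[C@@H]1C[C@]2(C)O[C@@H](C#C[Si](C(C)C)(C(C)C)C(C)C)[C@@H](OC2=O)[C@@H]1C(=C)C(=O)OC(C)(C)C | intermediate
22 | angelic acid, (2Z)-2-methylbut-2-enoic acid | C/C=C(/C)C(=O)O | starting material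
23 | angelic 2,4,6-trichlorobenzoic anhydride | C/C=C(/C)C(=O)OC(=O)c1c(Cl)cc(Cl)cc1Cl | intermediate
24 | (1S,3R,4R,5S,9S)-4-[3-(tert-butoxy)-3-oxoprop-1-en-2-yl]-1-methyl-7-oxo-9-[(triisopropylsilyl)ethynyl]-6,8-dioxabicyclo[3.2.2]nonan-3-yl (2Z)-2-methylbut-2-enoate | C/C=C(/C)C(=O)O[C@@H]1C[C@]2(C)O[C@@H](C#C[Si](C(C)C)(C(C)C)C(C)C)[C@@H](OC2=O)[C@@H]1C(=C)C(=O)OC(C)(C)C | intermediate
25 | (1S,3R,4R,5S,9S)-4-[3-(tert-butoxy)-3-oxoprop-1-en-2-yl]-9-ethynyl-1-methyl-7-oxo-6,8-dioxabicyclo[3.2.2]nonan-3-yl (2Z)-2-methylbut-2-enoate | C/C=C(/C)C(=O)O[C@@H]1C[C@]2(C)O[C@@H](C#C)[C@@H](OC2=O)[C@@H]1C(=C)C(=O)OC(C)(C)C | intermediate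
26 | (2S,4R,5S,6S,7S)-2-acryloyl-5-[3-(tert-butoxy)-3-oxoprop-1-en-2-yl]-7-ethynyl-6-hydroxy-2-methyloxepan-4-yl (2Z)-2-methylbut-2-enoate | C/C=C(/C)C(=O)O[C@@H]1C[C@@](C)(C(=O)C=C)O[C@@H](C#C)[C@@H](O)[C@@H]1C(=C)C(=O)OC(C)(C)C | intermediate
27 | 2-{(2S,4R,5S,6S,7S)-2-acryloyl-4-[(2Z)-2-methylbut-2-enoyloxy]-7-ethynyl-6-hydroxy-2-methyloxepan-5-yl}prop-2-enoic acid | C/C=C(/C)C(=O)O[C@@H]1C[C@@](C)(C(=O)C=C)O[C@@H](C#C)[C@@H](O)[C@@H]1C(=C)C(=O)O | intermediate
28 | (5S,6S,7R,8R,10S)-configured oxepane-fused α-methylene-γ-butyrolactone with the C8 angelate, methyl and acryloyl on C10 and ethynyl on C5 | C=C1C(=O)O[C@H]2[C@H]1[C@H](OC(=O)/C(C)=C\C)C[C@@](C)(C(=O)C=C)O[C@H]2C#C | intermediate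
29 | the same lactone with buta-1,3-dien-2-yl in place of ethynyl on C5 | C=C1C(=O)O[C@H]2[C@H]1[C@H](OC(=O)/C(C)=C\C)C[C@@](C)(C(=O)C=C)O[C@H]2C(=C)C=C | intermediate
30 | (5S,6S,7R,8R,10S)-8-angeloyloxy-5,10-epoxy-1-oxogermacra-2,4(15),11(13)-trien-12,6-olide (CNP0282559.1) | C=C1C(=O)O[C@H]2[C@H]1[C@H](OC(=O)/C(C)=C\C)C[C@]1(C)O[C@H]2C(=C)C=CC1=O | target

Total step count: 17. Longest linear sequence: 17 steps (1 to 30); every other building block is commercial and enters directly.

Steps most likely to fail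

Step 10. Carbenoid side reactions (cyclopropanation of the neighbouring exocyclic alkene, C–H insertion at C7, 1,2-hydride shift of the methyl carbenoid to an acrylate ester) may outrun capture by the ring oxygen. The fallback makes the same C9–C10 bond by polar steps without a carbenoid; it sets out from 14 and comes back at 19. Acylation of 14 with 2-bromopropanoyl bromide (pyridine, CH2Cl2, 0 °C) should give the 2-bromopropanoate F1. AgBF4 in CH2Cl2 should then drive the ring oxygen onto the α-carbon to the same bridged oxonium ion, and added Bu4NBr should open it at the allylic O–CH2 carbon to give the 1,4-dioxan-2-one bearing a 2-(bromomethyl)allyl unit F2. LiN(SiMe3)2 (THF, −78 °C, high dilution) should form the lactone enolate, whose intramolecular allylic alkylation closes the oxepane to 19, C10 again being fixed by the lactone bridge.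

Step 17. The ruthenium carbene may fail to close the bridged seven-membered ring, or may oligomerise the vinyl ketone or the intermediate diene. The fallback closes the ring by radical chemistry; it sets out from 28 and comes back at 30. Bu3SnH and AIBN (benzene, 80 °C, slow addition) should add a stannyl radical to the alkyne terminus, and the vinyl radical at C4 should cyclise in the seven-endo mode onto the terminal carbon of the vinyl ketone to give the (tributylstannyl)methylidene ketone F4. HCl in CH2Cl2 (protodestannylation) should give the 2,3-dihydro compound F5, and IBX in DMSO/toluene at 70 °C should dehydrogenate C2–C3, the only enolisable position of the C1 ketone, to 30.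

Step 15. Double addition, conjugate addition to the new enone or attack at the angelate may compete with single addition to the lactone. The fallback goes through a stable amide; it sets out from 25 and comes back at 26. AlMe3 and MeNH(OMe)·HCl (CH2Cl2, 0 °C) should open the bridged lactone to the Weinreb amide with free C6 hydroxyl F3, and vinylmagnesium bromide (2.2 equiv, THF, −40 °C) should then give the enone 26 through the chelated tetrahedral intermediate.

Further compounds
F1 | step 10 | (2S,3S,4S)-4-[3-(tert-butoxy)-3-oxoprop-1-en-2-yl]-5-methylidene-2-[(triisopropylsilyl)ethynyl]oxan-3-yl 2-bromopropanoate | C=C1CO[C@@H](C#C[Si](C(C)C)(C(C)C)C(C)C)[C@@H](OC(=O)C(C)Br)[C@@H]1C(=C)C(=O)OC(C)(C)C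
F2 | step 10 | tert-butyl (3R)-4-(bromomethyl)-2-methylidene-3-{(2S,3S)-5-methyl-6-oxo-3-[(triisopropylsilyl)ethynyl]-1,4-dioxan-2-yl}pent-4-enoate (epimers at the methyl-bearing carbon) | CC1O[C@@H](C#C[Si](C(C)C)(C(C)C)C(C)C)[C@@H](OC1=O)[C@@H](C(=C)CBr)C(=C)C(=O)OC(C)(C)C
F3 | step 15 | (2S,4R,5S,6S,7S)-5-[3-(tert-butoxy)-3-oxoprop-1-en-2-yl]-7-ethynyl-6-hydroxy-2-[methoxy(methyl)carbamoyl]-2-methyloxepan-4-yl (2Z)-2-methylbut-2-enoate | C/C=C(/C)C(=O)O[C@@H]1C[C@@](C)(C(=O)N(C)OC)O[C@@H](C#C)[C@@H](O)[C@@H]1C(=C)C(=O)OC(C)(C)C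
F4 | step 17 | 2,3-dihydro-30 carrying a (tributylstannyl)methylidene group on C4 in place of the methylidene | C=C1C(=O)O[C@H]2[C@H]1[C@H](OC(=O)/C(C)=C\C)C[C@]1(C)O[C@H]2C(=C[Sn](CCCC)(CCCC)CCCC)CCC1=O
F5 | step 17 | 2,3-dihydro-30 (C2–C3 saturated) | C=C1C(=O)O[C@H]2[C@H]1[C@H](OC(=O)/C(C)=C\C)C[C@]1(C)O[C@H]2C(=C)CCC1=O
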